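**Plan**

1. Cuts: the three ester C–O bonds and the side-chain carbinol/isobutenyl unit; then the CH(CH3)–CH2 unit, via a ring-fused unsaturated δ-lactone, back to a cyclohexenecarboxylic acid; then, in one cut, the ring σ bond CH(side chain)–CH(O-angelate) together with the ring C=C(CH3) π bond, by a ring-contracting Ireland–Claisen rearrangement.
2. Enabling feature: in the cyclohexene, the angelate-bearing CH is allylic to the CH=C(CH3) alkene and bonded to the ring CH whose exocyclic carbon can be a carboxyl carbon (a γ,δ-unsaturated acid). The ring CH2–CH(OAc) pair already joins that CH to the C(CH3) carbon, so the allyl and ketene-acetal halves fit into one δ-lactone.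
3. Forward: chiral-pool keto ester 5 → alkynylation/lactonisation → (Z)-enol ether δ-lactone 12 → [3,3] ring contraction builds the cyclohexene (15) → methyl ketone → temporary fused unsaturated lactone 19 → conjugate reduction → lactone opening by the isobutenyl unit → angelate, carbinol, acetates.
4. Stereochemistry: the ring CH(OAc) centre is bought; the lactone quaternary carbinol comes from Cram-chelate control; the CH(side chain) and CH(O-angelate) centres are relayed from these and from the (Z)-alkene geometry in the [3,3] step; CH(CH3) comes from axial hydride delivery to the rigid trans-fused lactone; the side-chain carbinol from CBS reagent control.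

Key step: step 7

Assumption: compounds 1, 6 and 7 and the reagents named (angelic acid, 1-bromo-2-methylprop-1-ene, diethylphosphonoacetic acid, Me2BBr) are taken as commercial; the ester at the ring carbinol is the (Z)-2-methylbut-2-enoate (angelate).

**Step 1**
Reactants: 1 (R)-5-oxotetrahydrofuran-2-carboxylic acid
Product: 2 (R)-N-methoxy-N-methyl-5-oxotetrahydrofuran-2-carboxamide
Conditions: 1,1'-carbonyldiimidazole, CH2Cl2, 0 °C to rt; then MeNH(OMe)·HCl, rt
Reagents that add atoms: N,O-dimethylhydroxylamine hydrochloride, CNOC.Cl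
Why: Activation of the acid as its acyl imidazole and amidation (Weinreb amide formation) should proceed without touching the γ-lactone or the stereocenter.

**Step 2**
Reactants: 2 (R)-N-methoxy-N-methyl-5-oxotetrahydrofuran-2-carboxamide
Product: 4 methyl (R)-5-[methoxy(methyl)amino]-4-(methoxymethoxy)-5-oxopentanoate, via hydroxy ester 3 (not isolated)
Conditions: K2CO3 (cat.), MeOH, 0 °C; concentrate; then MOMCl, iPr2NEt, CH2Cl2, 0 °C to rt
Reagents that add atoms: methanol, CO; chloromethyl methyl ether, COCCl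
Why: Base-catalysed lactone methanolysis (transesterification) should open the activated γ-lactone, and immediate O-alkylation with MOMCl traps the secondary alcohol before it relactonises and installs a chelating α-alkoxy group.

**Step 3**
Reactants: 4 methyl (R)-5-[methoxy(methyl)amino]-4-(methoxymethoxy)-5-oxopentanoate
Product: 5 methyl (R)-4-(methoxymethoxy)-5-oxohexanoate
Conditions: MeMgBr, THF, −78 to −20 °C
Reagents that add atoms: methylmagnesium bromide, C[Mg]Br
Why: Weinreb ketone synthesis, in which the chelated tetrahedral adduct stops at the ketone stage and the α-alkoxy amide reacts faster than the methyl ester at low temperature.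

**Step 4**
Reactants: 6 4-methoxybenzyl alcohol; 7 trichloroethylene
Product: 8 (E)-1,2-dichlorovinyl 4-methoxybenzyl ether
Conditions: KH, THF, 0 °C to rt; then 7, −50 °C to rt
Reagents that add atoms: none
Why: Addition of the potassium alkoxide to dichloroacetylene formed in situ from trichloroethylene (addition–elimination) is the standard entry to 1,2-dichlorovinyl ethers, the precursors of alkynyl ethers.

**Step 5**
Reactants: 8 (E)-1,2-dichlorovinyl 4-methoxybenzyl ether; 5 methyl (R)-4-(methoxymethoxy)-5-oxohexanoate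
Product: 11 (5R,6R)-6-{[(4-methoxybenzyl)oxy]ethynyl}-5-(methoxymethoxy)-6-methyltetrahydro-2H-pyran-2-one, via lithium alkoxyacetylide 9 (not isolated), via tertiary alkoxide adduct 10 (not isolated)
Conditions: 8, n-BuLi (2.1 equiv), Et2O, −78 to −40 °C; then 5 premixed with MgBr2·OEt2, CH2Cl2, −78 °C; then rt
Reagents that add atoms: none
Why: Elimination and chlorine–lithium exchange give the lithium alkoxyacetylide, whose Cram-chelate-controlled 1,2-addition to the MgBr2-chelated α-alkoxy ketone (attack anti to the ester-bearing chain) sets the quaternary carbinol with the alkynyl group cis to the MOM ether, and the tertiary alkoxide then lactonises onto the methyl ester (intramolecular transesterification).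

**Step 6**
Reactants: 11 (5R,6R)-6-{[(4-methoxybenzyl)oxy]ethynyl}-5-(methoxymethoxy)-6-methyltetrahydro-2H-pyran-2-one
Product: 12 (5R,6R)-6-{(Z)-2-[(4-methoxybenzyl)oxy]ethenyl}-5-(methoxymethoxy)-6-methyltetrahydro-2H-pyran-2-one
Conditions: H2 (1 atm), Pd/CaCO3 poisoned with Pb(OAc)2, quinoline, EtOAc–Et3N, rt
Reagents that add atoms: none
Why: Lindlar semihydrogenation adds H2 syn to the alkynyl ether and should stop at the (Z)-enol ether, fixing the alkene geometry that the next step translates into the carbinol configuration.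

**Step 7**
Reactants: 12 (5R,6R)-6-{(Z)-2-[(4-methoxybenzyl)oxy]ethenyl}-5-(methoxymethoxy)-6-methyltetrahydro-2H-pyran-2-one
Product: 15 (1R,2R,5R)-2-[(4-methoxybenzyl)oxy]-5-(methoxymethoxy)-4-methylcyclohex-3-ene-1-carboxylic acid, via silyl ketene acetal 13 (not isolated), via silyl ester 14 (not isolated)
Conditions: LiN(iPr)2, TBSCl, THF–DMPU, −78 °C to rt; then toluene, 80 °C; then THF–H2O, rt
Reagents that add atoms: none
Why: LiN(iPr)2 enolises the lactone at C3 and TBSCl traps the enolate on oxygen to give the cyclic silyl ketene acetal 13, which on warming undergoes a concerted suprafacial [3,3]-sigmatropic shift in which the lactone C6–O1 bond breaks while the enol-ether terminus bonds to C3 and the new C=C bond appears between the former C6 and the inner vinyl carbon. The closest known reaction type is the Ireland–Claisen rearrangement in its ring-contracting form (alkenyl lactone silyl ketene acetal to cycloalkenecarboxylic acid). The cyclohexene closes pericyclically, not by an ionic exo or endo attack: the four lactone carbons C3–C6 and the two vinyl carbons become the carbocycle through the only reachable transition state, a boat of bicyclo[2.2.2]octane shape with the alkenyl group axial. The new ring CH (former C3) is set by the lactone face on which the alkenyl group sits, that is by the quaternary carbinol C6, so that the carboxyl group ends up trans to the MOM ether at C5; the new carbinol carbon is set by the (Z) geometry of the enol ether, whose inside alkoxy group ends up trans to the carboxyl group and cis to the MOM ether. The step needs the concerted boat pathway to win over ionisation of the tertiary alkoxy-activated allylic C–O bond and over C-silylation; the ring constraint (no chair is possible), the donor alkoxy group at the bond-forming terminus (which accelerates Claisen rearrangements) and the non-polar solvent should secure this. The alkene inside the new ring can only be cis, so the configuration set in step 5 and the geometry set in step 6 pass directly into two of the three ring stereocenters.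

**Step 8**
Reactants: 15 (1R,2R,5R)-2-[(4-methoxybenzyl)oxy]-5-(methoxymethoxy)-4-methylcyclohex-3-ene-1-carboxylic acid
Product: 16 1-[(1R,2R,5R)-2-[(4-methoxybenzyl)oxy]-5-(methoxymethoxy)-4-methylcyclohex-3-en-1-yl]ethan-1-one
Conditions: MeLi (3 equiv), Et2O, 0 °C to rt; inverse aqueous quench
Reagents that add atoms: methyllithium, [Li]C
Why: Addition of methyllithium to the lithium carboxylate gives a geminal dialkoxide that collapses to the methyl ketone only on work-up (acid-to-ketone synthesis), and the α-stereocenter stays in its more stable trans arrangement.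

**Step 9**
Reactants: 16 1-[(1R,2R,5R)-2-[(4-methoxybenzyl)oxy]-5-(methoxymethoxy)-4-methylcyclohex-3-en-1-yl]ethan-1-one
Product: 17 1-[(1R,2R,5R)-2-hydroxy-5-(methoxymethoxy)-4-methylcyclohex-3-en-1-yl]ethan-1-one
Conditions: DDQ, CH2Cl2–pH 7 buffer, 0 °C
Reagents that add atoms: none
Why: Oxidative cleavage of the 4-methoxybenzyl ether by DDQ (benzylic hydride abstraction, then hydrolysis of the oxocarbenium ion) is selective over the MOM acetal and the ring alkene.

**Step 10**
Reactants: 17 1-[(1R,2R,5R)-2-hydroxy-5-(methoxymethoxy)-4-methylcyclohex-3-en-1-yl]ethan-1-one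
Product: 19 (4aS,6R,8aR)-6-(methoxymethoxy)-4,7-dimethyl-4a,5,6,8a-tetrahydro-2H-chromen-2-one, via phosphonoacetate ester 18 (not isolated)
Conditions: (EtO)2P(O)CH2CO2H, DCC, DMAP (cat.), CH2Cl2, 0 °C; filter; then LiCl, iPr2NEt, MeCN, rt
Reagents that add atoms: diethylphosphonoacetic acid, OC(=O)CP(=O)(OCC)OCC
Why: Steglich esterification followed by an intramolecular Horner–Wadsworth–Emmons olefination under Masamune–Roush conditions should close the trans-fused α,β-unsaturated δ-lactone, because the phosphonate is far more acidic than the ketone α-hydrogen and ring closure should outrun β-elimination.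

**Step 11**
Reactants: 19 (4aS,6R,8aR)-6-(methoxymethoxy)-4,7-dimethyl-4a,5,6,8a-tetrahydro-2H-chromen-2-one
Product: 20 (4R,4aS,6R,8aS)-6-(methoxymethoxy)-4,7-dimethyl-3,4,4a,5,6,8a-hexahydro-2H-chromen-2-one
Conditions: Cu(OAc)2·H2O (5 mol %), 1,2-bis(diphenylphosphino)benzene (5 mol %), (MeO)2MeSiH, t-BuOH, toluene, rt
Reagents that add atoms: none
Why: Copper hydride conjugate reduction is chemoselective for the unsaturated lactone, and axial hydride delivery to C4 of the rigid trans-fused lactone (anti to the axial hydrogen at C4a, the sense known for conjugate additions to 6-substituted dihydropyranones) should leave the new methyl group equatorial, which is the required (R) centre.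

**Step 12**
Reactants: 20 (4R,4aS,6R,8aS)-6-(methoxymethoxy)-4,7-dimethyl-3,4,4a,5,6,8a-hexahydro-2H-chromen-2-one
Product: 21 (6R)-6-[(1S,2S,5R)-2-hydroxy-5-(methoxymethoxy)-4-methylcyclohex-3-en-1-yl]-2-methylhept-2-en-4-one
Conditions: 2-methylprop-1-enyllithium (from 1-bromo-2-methylprop-1-ene, t-BuLi (2 equiv), Et2O, −78 °C), THF, −78 °C; cold aqueous quench
Reagents that add atoms: 2-methylprop-1-enyllithium, [Li]C=C(C)C, made in the flask from 1-bromo-2-methylprop-1-ene, BrC=C(C)C
Why: Mono-addition of an alkenyllithium to a lactone at −78 °C should stop at the tetrahedral lithium hemiketalate, which opens on work-up to the conjugated δ-hydroxy enone.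

**Step 13**
Reactants: 21 (6R)-6-[(1S,2S,5R)-2-hydroxy-5-(methoxymethoxy)-4-methylcyclohex-3-en-1-yl]-2-methylhept-2-en-4-one
Product: 22 (1S,4R,6S)-4-(methoxymethoxy)-3-methyl-6-[(2R)-6-methyl-4-oxohept-5-en-2-yl]cyclohex-2-en-1-yl (2Z)-2-methylbut-2-enoate
Conditions: angelic acid, 2,4,6-trichlorobenzoyl chloride, Et3N, toluene, rt; then 21, toluene, 80 °C
Reagents that add atoms: angelic acid [(Z)-2-methylbut-2-enoic acid], C/C=C(/C)C(=O)O
Why: Yamaguchi-type esterification through the mixed 2,4,6-trichlorobenzoic anhydride without DMAP should acylate the hindered secondary alcohol at the less hindered angeloyl carbonyl and avoid the (Z)-to-(E) isomerisation that nucleophilic catalysts cause.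

**Step 14**
Reactants: 22 (1S,4R,6S)-4-(methoxymethoxy)-3-methyl-6-[(2R)-6-methyl-4-oxohept-5-en-2-yl]cyclohex-2-en-1-yl (2Z)-2-methylbut-2-enoate
Product: 23 (1S,4R,6S)-4-hydroxy-3-methyl-6-[(2R)-6-methyl-4-oxohept-5-en-2-yl]cyclohex-2-en-1-yl (2Z)-2-methylbut-2-enoate
Conditions: Me2BBr, CH2Cl2, −78 °C; then THF–aq. NaHCO3
Reagents that add atoms: none
Why: Dimethylboron bromide cleaves the MOM acetal at −78 °C by coordination to the methoxy oxygen and bromide attack at the acetal carbon (Lewis acid acetal cleavage), conditions that the esters, the enone and the allylic C–O bonds should survive; it is done before the acid-sensitive side-chain allylic alcohol exists.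

**Step 15**
Reactants: 23 (1S,4R,6S)-4-hydroxy-3-methyl-6-[(2R)-6-methyl-4-oxohept-5-en-2-yl]cyclohex-2-en-1-yl (2Z)-2-methylbut-2-enoate
Product: 24 (1S,4R,6S)-4-hydroxy-6-[(2R,4R)-4-hydroxy-6-methylhept-5-en-2-yl]-3-methylcyclohex-2-en-1-yl (2Z)-2-methylbut-2-enoate
Conditions: (S)-2-methyl-CBS-oxazaborolidine (0.2 equiv), catecholborane, toluene, −78 °C
Reagents that add atoms: none
Why: Corey–Bakshi–Shibata reduction, in which the alkenyl group acts as the large substituent so that the (S)-oxazaborolidine should give the (R)-allylic alcohol under reagent control, while catecholborane at low temperature leaves the alkenes and esters alone.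

**Step 16**
Reactants: 24 (1S,4R,6S)-4-hydroxy-6-[(2R,4R)-4-hydroxy-6-methylhept-5-en-2-yl]-3-methylcyclohex-2-en-1-yl (2Z)-2-methylbut-2-enoate
Product: 25 (1S,4R,6S)-4-acetoxy-6-[(2R,4R)-4-acetoxy-6-methylhept-5-en-2-yl]-3-methylcyclohex-2-en-1-yl (2Z)-2-methylbut-2-enoate
Conditions: Ac2O, pyridine, DMAP (cat.), CH2Cl2, 0 °C to rt
Reagents that add atoms: acetic anhydride, CC(=O)OC(C)=O
Why: DMAP-catalysed acylation of both free secondary alcohols with acetic anhydride should complete the target without affecting the angelate.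

**Compound list**

1 | (R)-5-oxotetrahydrofuran-2-carboxylic acid | O=C1CC[C@H](C(=O)O)O1 | starting material
2 | (R)-N-methoxy-N-methyl-5-oxotetrahydrofuran-2-carboxamide | CON(C)C(=O)[C@H]1CCC(=O)O1 | intermediate
3 | methyl (R)-4-hydroxy-5-[methoxy(methyl)amino]-5-oxopentanoate | COC(=O)CC[C@@H](O)C(=O)N(C)OC | intermediate
4 | methyl (R)-5-[methoxy(methyl)amino]-4-(methoxymethoxy)-5-oxopentanoate | COC(=O)CC[C@@H](OCOC)C(=O)N(C)OC | intermediate
5 | methyl (R)-4-(methoxymethoxy)-5-oxohexanoate | COC(=O)CC[C@@H](OCOC)C(C)=O | intermediate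
6 | 4-methoxybenzyl alcohol | COc1ccc(CO)cc1 | starting material
7 | trichloroethylene | ClC=C(Cl)Cl | starting material
8 | (E)-1,2-dichlorovinyl 4-methoxybenzyl ether | COc1ccc(CO/C(Cl)=C\Cl)cc1 | intermediate
9 | lithium [(4-methoxybenzyl)oxy]ethynide | [Li]C#COCc1ccc(OC)cc1 | intermediate
10 | lithium alkoxide of methyl (4R,5R)-5-hydroxy-7-[(4-methoxybenzyl)oxy]-4-(methoxymethoxy)-5-methylhept-6-ynoate | COC(=O)CC[C@@H](OCOC)[C@](C)([O-])C#COCc1ccc(OC)cc1.[Li+] | intermediate
11 | (5R,6R)-6-{[(4-methoxybenzyl)oxy]ethynyl}-5-(methoxymethoxy)-6-methyltetrahydro-2H-pyran-2-one | O=C1CC[C@@H](OCOC)[C@@](C)(C#COCc2ccc(OC)cc2)O1 | intermediate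
12 | (5R,6R)-6-{(Z)-2-[(4-methoxybenzyl)oxy]ethenyl}-5-(methoxymethoxy)-6-methyltetrahydro-2H-pyran-2-one | O=C1CC[C@@H](OCOC)[C@@](C)(/C=C\OCc2ccc(OC)cc2)O1 | intermediate
13 | tert-butyl{[(2R,3R)-2-{(Z)-2-[(4-methoxybenzyl)oxy]ethenyl}-3-(methoxymethoxy)-2-methyl-3,4-dihydro-2H-pyran-6-yl]oxy}dimethylsilane | CC(C)(C)[Si](C)(C)OC1=CC[C@@H](OCOC)[C@@](C)(/C=C\OCc2ccc(OC)cc2)O1 | intermediate
14 | tert-butyldimethylsilyl (1R,2R,5R)-2-[(4-methoxybenzyl)oxy]-5-(methoxymethoxy)-4-methylcyclohex-3-ene-1-carboxylate | COc1ccc(CO[C@@H]2C=C(C)[C@H](OCOC)C[C@H]2C(=O)O[Si](C)(C)C(C)(C)C)cc1 | intermediate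
15 | (1R,2R,5R)-2-[(4-methoxybenzyl)oxy]-5-(methoxymethoxy)-4-methylcyclohex-3-ene-1-carboxylic acid | COc1ccc(CO[C@@H]2C=C(C)[C@H](OCOC)C[C@H]2C(=O)O)cc1 | intermediate
16 | 1-[(1R,2R,5R)-2-[(4-methoxybenzyl)oxy]-5-(methoxymethoxy)-4-methylcyclohex-3-en-1-yl]ethan-1-one | COc1ccc(CO[C@@H]2C=C(C)[C@H](OCOC)C[C@H]2C(C)=O)cc1 | intermediate
17 | 1-[(1R,2R,5R)-2-hydroxy-5-(methoxymethoxy)-4-methylcyclohex-3-en-1-yl]ethan-1-one | O[C@@H]1C=C(C)[C@H](OCOC)C[C@H]1C(C)=O | intermediate
18 | (1R,4R,6R)-6-acetyl-4-(methoxymethoxy)-3-methylcyclohex-2-en-1-yl 2-(diethoxyphosphoryl)acetate | CCOP(=O)(CC(=O)O[C@@H]1C=C(C)[C@H](OCOC)C[C@H]1C(C)=O)OCC | intermediate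
19 | (4aS,6R,8aR)-6-(methoxymethoxy)-4,7-dimethyl-4a,5,6,8a-tetrahydro-2H-chromen-2-one | CC1=CC(=O)O[C@@H]2C=C(C)[C@H](OCOC)C[C@@H]12 | intermediate
20 | (4R,4aS,6R,8aS)-6-(methoxymethoxy)-4,7-dimethyl-3,4,4a,5,6,8a-hexahydro-2H-chromen-2-one | C[C@@H]1CC(=O)O[C@@H]2C=C(C)[C@H](OCOC)C[C@@H]12 | intermediate
21 | (6R)-6-[(1S,2S,5R)-2-hydroxy-5-(methoxymethoxy)-4-methylcyclohex-3-en-1-yl]-2-methylhept-2-en-4-one | O[C@@H]1C=C(C)[C@H](OCOC)C[C@H]1[C@H](C)CC(=O)C=C(C)C | intermediate
22 | (1S,4R,6S)-4-(methoxymethoxy)-3-methyl-6-[(2R)-6-methyl-4-oxohept-5-en-2-yl]cyclohex-2-en-1-yl (2Z)-2-methylbut-2-enoate | C/C=C(/C)C(=O)O[C@@H]1C=C(C)[C@H](OCOC)C[C@H]1[C@H](C)CC(=O)C=C(C)C | intermediate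
23 | (1S,4R,6S)-4-hydroxy-3-methyl-6-[(2R)-6-methyl-4-oxohept-5-en-2-yl]cyclohex-2-en-1-yl (2Z)-2-methylbut-2-enoate | C/C=C(/C)C(=O)O[C@@H]1C=C(C)[C@H](O)C[C@H]1[C@H](C)CC(=O)C=C(C)C | intermediate
24 | (1S,4R,6S)-4-hydroxy-6-[(2R,4R)-4-hydroxy-6-methylhept-5-en-2-yl]-3-methylcyclohex-2-en-1-yl (2Z)-2-methylbut-2-enoate | C/C=C(/C)C(=O)O[C@@H]1C=C(C)[C@H](O)C[C@H]1[C@H](C)C[C@H](C=C(C)C)O | intermediate
25 | (1S,4R,6S)-4-acetoxy-6-[(2R,4R)-4-acetoxy-6-methylhept-5-en-2-yl]-3-methylcyclohex-2-en-1-yl (2Z)-2-methylbut-2-enoate | C/C=C(/C)C(=O)O[C@@H]1C=C(C)[C@H](OC(C)=O)C[C@H]1[C@H](C)C[C@H](C=C(C)C)OC(C)=O | target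

**Step count and risks**

Total steps: 16. Longest linear sequence: 15 steps (from 1 through steps 1–3 and 5–16); step 4 is a one-step branch that prepares 8.

Steps most likely to fail:

Step 7. The tertiary, alkoxy-activated allylic C–O bond of the silyl ketene acetal may ionise (ion-pair recombination or elimination to a dienyl ether) faster than the concerted boat rearrangement, or silylation may occur on carbon. The fallback builds the same cyclohexene by aldol addition and ring-closing metathesis; it sets out from 5 and comes back at 17. Wittig methylenation of 5 (Ph3P=CH2, THF) should give methyl (R)-4-(methoxymethoxy)-5-methylhex-5-enoate F1. Saponification (LiOH, THF–H2O) gives (R)-4-(methoxymethoxy)-5-methylhex-5-enoic acid F2. Acylation of lithiated (S)-4-benzyloxazolidin-2-one through the pivaloyl mixed anhydride gives (S)-4-benzyl-3-[(R)-4-(methoxymethoxy)-5-methylhex-5-enoyl]oxazolidin-2-one F3. The MgCl2-catalysed anti-selective aldol addition to (E)-cinnamaldehyde (MgCl2, Et3N, Me3SiCl, EtOAc) should give the trimethylsilyl ether of the (2R,3R)-anti adduct F4; the auxiliary controls the α-centre and the anti mode the carbinol. Desilylation (CF3CO2H, MeOH) gives the free anti aldol adduct F5. Ring-closing metathesis with the second-generation Grubbs catalyst, RuCl2(=CHPh)(H2IMes)(PCy3), closes the trisubstituted ring alkene with loss of styrene and gives the cyclohexenol imide F6. Transamidation (MeNH(OMe)·HCl, Me3Al) gives (1R,2R,5R)-2-hydroxy-N-methoxy-5-(methoxymethoxy)-N,4-dimethylcyclohex-3-ene-1-carboxamide F7, and MeMgBr then gives 17.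

Step 5. The benzylic alkynyl ether anion may decompose before it adds, chelation may not dominate (poor facial selectivity at the new quaternary carbinol), or the tertiary alkoxide may not lactonise. The fallback introduces the enol-ether oxygen by C–O coupling instead of an alkynyl ether nucleophile; it sets out from 5 and comes back at 12. Chelation-controlled addition of ethynylmagnesium bromide (MgBr2·OEt2, CH2Cl2–THF, −78 °C to rt) with lactonisation should give (5R,6R)-6-ethynyl-5-(methoxymethoxy)-6-methyltetrahydro-2H-pyran-2-one F8. Rhodium-catalysed trans-hydroboration ([Rh(cod)Cl]2, P(iPr)3, Et3N, pinacolborane) should give (5R,6R)-5-(methoxymethoxy)-6-methyl-6-[(Z)-2-(4,4,5,5-tetramethyl-1,3,2-dioxaborolan-2-yl)ethenyl]tetrahydro-2H-pyran-2-one F9. Cu(OAc)2-promoted coupling of this alkenylboronate with 4-methoxybenzyl alcohol (Et3N, air), which retains the alkene geometry, then gives 12.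

Step 12. The lithium hemiketalate may collapse before the quench, leading to a second addition or conjugate addition, or the alkenyllithium may enolise the lactone. The fallback passes through an amide that cannot over-add; it sets out from 20 and comes back at 21. Aminolysis of 20 (MeNH(OMe)·HCl, Me3Al, CH2Cl2) should give (R)-3-[(1S,2S,5R)-2-hydroxy-5-(methoxymethoxy)-4-methylcyclohex-3-en-1-yl]-N-methoxy-N-methylbutanamide F10. Silylation (Et3SiCl, imidazole) gives its triethylsilyl ether F11. Addition of 2-methylprop-1-enylmagnesium bromide (THF, 0 °C) gives (R)-6-[(1S,2S,5R)-5-(methoxymethoxy)-4-methyl-2-(triethylsilyloxy)cyclohex-3-en-1-yl]-2-methylhept-2-en-4-one F12, and HF·pyridine then gives 21.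

**Further compounds**

F1 | step 7 | methyl (R)-4-(methoxymethoxy)-5-methylhex-5-enoate | C=C(C)[C@H](OCOC)CCC(=O)OC
F2 | step 7 | (R)-4-(methoxymethoxy)-5-methylhex-5-enoic acid | C=C(C)[C@H](OCOC)CCC(=O)O
F3 | step 7 | (S)-4-benzyl-3-[(R)-4-(methoxymethoxy)-5-methylhex-5-enoyl]oxazolidin-2-one | C=C(C)[C@H](OCOC)CCC(=O)N1[C@@H](Cc2ccccc2)COC1=O
F4 | step 7 | (S)-4-benzyl-3-{(2R,3R,4E)-2-[(R)-2-(methoxymethoxy)-3-methylbut-3-enyl]-5-phenyl-3-(trimethylsilyloxy)pent-4-enoyl}oxazolidin-2-one | C[Si](C)(C)O[C@H](/C=C/c1ccccc1)[C@@H](C[C@@H](OCOC)C(C)=C)C(=O)N1[C@@H](Cc2ccccc2)COC1=O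
F5 | step 7 | (S)-4-benzyl-3-{(2R,3R,4E)-3-hydroxy-2-[(R)-2-(methoxymethoxy)-3-methylbut-3-enyl]-5-phenylpent-4-enoyl}oxazolidin-2-one | O[C@H](/C=C/c1ccccc1)[C@@H](C[C@@H](OCOC)C(C)=C)C(=O)N1[C@@H](Cc2ccccc2)COC1=O
F6 | step 7 | (S)-4-benzyl-3-{[(1R,2R,5R)-2-hydroxy-5-(methoxymethoxy)-4-methylcyclohex-3-en-1-yl]carbonyl}oxazolidin-2-one | O[C@@H]1C=C(C)[C@H](OCOC)C[C@H]1C(=O)N2[C@@H](Cc3ccccc3)COC2=O
F7 | step 7 | (1R,2R,5R)-2-hydroxy-N-methoxy-5-(methoxymethoxy)-N,4-dimethylcyclohex-3-ene-1-carboxamide | O[C@@H]1C=C(C)[C@H](OCOC)C[C@H]1C(=O)N(C)OC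
F8 | step 5 | (5R,6R)-6-ethynyl-5-(methoxymethoxy)-6-methyltetrahydro-2H-pyran-2-one | O=C1CC[C@@H](OCOC)[C@@](C)(C#C)O1
F9 | step 5 | (5R,6R)-5-(methoxymethoxy)-6-methyl-6-[(Z)-2-(4,4,5,5-tetramethyl-1,3,2-dioxaborolan-2-yl)ethenyl]tetrahydro-2H-pyran-2-one | O=C1CC[C@@H](OCOC)[C@@](C)(/C=C\B2OC(C)(C)C(C)(C)O2)O1
F10 | step 12 | (R)-3-[(1S,2S,5R)-2-hydroxy-5-(methoxymethoxy)-4-methylcyclohex-3-en-1-yl]-N-methoxy-N-methylbutanamide | O[C@@H]1C=C(C)[C@H](OCOC)C[C@H]1[C@H](C)CC(=O)N(C)OC
F11 | step 12 | (R)-N-methoxy-3-[(1S,2S,5R)-5-(methoxymethoxy)-4-methyl-2-(triethylsilyloxy)cyclohex-3-en-1-yl]-N-methylbutanamide | CC[Si](CC)(CC)O[C@@H]1C=C(C)[C@H](OCOC)C[C@H]1[C@H](C)CC(=O)N(C)OC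
F12 | step 12 | (R)-6-[(1S,2S,5R)-5-(methoxymethoxy)-4-methyl-2-(triethylsilyloxy)cyclohex-3-en-1-yl]-2-methylhept-2-en-4-one | CC[Si](CC)(CC)O[C@@H]1C=C(C)[C@H](OCOC)C[C@H]1[C@H](C)CC(=O)C=C(C)C
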